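A small charge can still pose a long question. You put 3.0 M of solid substrate into the flask, and Sunday's run is this very flask, followed to 60.0 s.

| flask | solid substrate | remark | time |
|---|---|---|---|
| Sunday's | 3 M | the very flask that is asked about, followed so far |  |
| flask | 3.0 M |  | 6.0 min |
- Sunday's (time / s: target / %, isomer of the product / %): 15.0: 28.2, 33.3; 30.0: 41.3, 53.2; 50.0: 39.3, 52.0; 60.0: 38.5, 52.2

(each reading ± 0.3 percentage points)
- ratio of target to isomer of the product at 2.0 s
- ratio of target to isomer of the product at 6.0 min
- which of target and isomer of the product there is more of at 6.0 min
- in percentages every species weighs as the solid substrate in it: one side product counts as two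
- as a solid, counted per litre of solution: solid substrate
- steps that have been proposed: starting material -> target; third conformer -> third product; other conformer -> isomer of the product; starting material + target -> side product; starting material <-> other conformer; other conformer <-> third conformer; target -> over-reaction product; solid substrate <-> starting material
- at the start none of the solid substrate is in solution

After 30.0 s, isomer of the product stays near 52.2%, so the late ratio hangs on target. Target goes from 41.3% to 38.5% between 30.0 s and 60.0 s. Taken as a first-order loss, that fall gives h = 4.94 min, the read half-life of target.

But those readings span 30.0 s, and the asked time lies 300 s beyond them. So their scatter counts 10.0-fold. My reckoning for the ratio at 6.0 min is 0.366. Two standard deviations put it between 0.293 and 0.456. Its top stays below 1, so my reckoning puts isomer of the product ahead at 6.0 min.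

The forecast gives a ratio of 1.2 at 2.0 s and 0.37 at 6.0 min, with isomer of the product ahead: “The target decays slowly, from 41.3 to 38.5 over 30 s, giving k ≈ 0.0023 per second, consistent with first-order over-reaction”. Its late ratio and mine rest on the same fall of target, so their agreement is no check.

The flask gives 0.947 at 2.0 s and 0.305 at 6.0 min, with isomer of the product ahead.

    starting material → target (k = 0.431 s⁻¹)
    third conformer → third product (k = 0.950 s⁻¹)
    other conformer → isomer of the product (k = 0.747 s⁻¹)
    starting material + target → side product (k = 0.0143 M⁻¹ s⁻¹)
    starting material ⇌ other conformer (K = 0.744, k = 5.44 s⁻¹)
    other conformer ⇌ third conformer (K = 1.70, k = 0.0284 s⁻¹)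
    target → over-reaction product (k = 0.00291 s⁻¹)
    solid substrate ⇌ starting material, rate k8*(cs8 - [starting material]) while solid is left; crystals form when [starting material] > cs8 (solubility = 1.70 M, k = 0.0929 s⁻¹)

At 6.0 min the flask holds 15.9% of target against 52.3% of isomer of the product. Its ratio lies just above the foot of my range. In percent of the charge, h carries target in this flask from Sunday's reading of 38.5% to 19.1% at 6.0 min, and the foot of my range corresponds to 15.3%. At 6.0 min the neighbouring flask, charged with 1.8 M of solid substrate, holds 15.9% of target, more than that foot.

The readings are simulated with constants of no real substance; scatter was added.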